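The earlier runs and the new flask were computed with made-up constants; scatter was added.

Multiply before fitting.

| setting | midnight | winter | Monday's | Tuesday's | Sunday's |
|---|---|---|---|---|---|
| substrate | 0.046 M | 0.11 M | 0.040 M | 0.060 M | 0.10 M |
| reagent | 1.5 equiv | 1.5 equiv | 1.50 equiv | 1.50 equiv | 1.50 equiv |
| remark | run made earlier | run made earlier |  |  |  |
| time |  |  | 20 h | 20 h | 20 h |

| run | time / h | tris adduct / % |
|---|---|---|
| midnight | 0.667 | 0.1 |
| midnight | 2.00 | 2.8 |
| midnight | 4.00 | 6.5 |
| midnight | 5.00 | 7.6 |
| midnight | 8.00 | 10.3 |
| midnight | 10.0 | 9.5 |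
| winter | 0.833 | 3.1 |
| winter | 1.33 | 5.1 |
| winter | 2.00 | 7.6 |
| winter | 4.00 | 8.6 |
| winter | 6.00 | 10.4 |
| winter | 10.0 | 10.4 |

(readings scatter by 0.5 percentage points)

- [tris adduct] at the end for Monday's, Tuesday's, Sunday's, in this order
- the course of these numbers from the first flask to the last (rises, then falls / hardly changes / falls, then rises / rises all the way / falls all the way)

- the numbers in the tables scatter by 0.5 percentage points (one standard deviation)
- "hardly changes" means that all values lie within two and a half points (for a concentration: within two and a half percent of the largest)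

Both earlier runs carry 1.5 equiv of reagent, so the reagent charge moves with the substrate charge. At fixed equivalents, if each step joins two partners, the percent formed depends on substrate charged times time elapsed. Monday's flask ends at 0.800 M·h of that product, the reach.

The tables can test this. The midnight run at 5.00 h has reach 0.230 M·h and reads 7.6%. The winter run at 2.00 h has reach 0.220 M·h and reads 7.6%. So I lay both runs on one curve.

The winter run then reads 10.4% at reach 0.660 M·h and 10.4% at reach 1.10 M·h, so the curve is flat there. Monday's reach lies inside that stretch. But Tuesday's 1.20 M·h and Sunday's 2.00 M·h lie past it, so for those flasks I extrapolate.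

I commit to 10.4% of each charge: 0.00416 M, 0.00624 M and 0.0104 M, rising from flask to flask.

The forecast gives 0.0041 M, 0.0061 M and 0.0102 M, a little below mine, and rises all the way, saying “Both runs level off at the same share of the charge”.

The flasks give 0.00405 M, 0.00608 M and 0.0101 M: rises all the way.

    reagent + tris adduct → tetra adduct + by-product (k = 0.00344 M⁻¹ s⁻¹)
    reagent + double product → tris adduct + by-product (k = 0.00158 M⁻¹ s⁻¹)
    reagent + single product → double product + by-product (k = 0.00379 M⁻¹ s⁻¹)
    substrate + reagent → single product + by-product (k = 0.00164 M⁻¹ s⁻¹)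
    substrate ⇌ dormant form (K = 0.510, k = 1.19 × 10⁻⁵ s⁻¹)

In Monday's flask at 20.0 h the reagent is the limiting reagent, with 0.48% of its charge left beside 22% of the substrate. Set by reach, the reagent remainders fall in order. Tuesday's flask at 10.0 h, reach 0.600 M·h, keeps 1.57%. Monday's flask at its end, reach 0.800 M·h, keeps 0.480%. Sunday's flask at 10.0 h, reach 1.00 M·h, keeps 0.0957%.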